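| flask | starting material | partner | remark | time |
|---|---|---|---|---|
| Wednesday's | 0.13 M (in portions, 3) | 0.52 M | run made earlier; portions every 3.0 h |  |
| Saturday's | 0.52 M (in portions, 3) | 0.52 M | run made earlier; portions every 3.0 h |  |
| cedar | 0.26 M | 0.520 M | everything together at the start | 0.80 d |
| elm | 0.26 M (in portions, 3) | 0.520 M | the portions of starting material follow each other after 3.0 h, the first at the start | 2.5 d |

| run | time / h | target / % |
|---|---|---|
| Wednesday's | 2.50 | 0.2 |
| Wednesday's | 8.00 | 0.5 |
| Wednesday's | 15.0 | 4.8 |
| Wednesday's | 20.0 | 9.6 |
| Wednesday's | 30.0 | 23.4 |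
| Wednesday's | 40.0 | 38.2 |
| Wednesday's | 50.0 | 50.9 |
| Saturday's | 6.00 | 0.1 |
| Saturday's | 15.0 | 4.3 |
| Saturday's | 20.0 | 9.5 |
| Saturday's | 30.0 | 20.7 |
| Saturday's | 40.0 | 31.8 |
| Saturday's | 50.0 | 42.5 |

(standard deviation of a reading: 0.3 percentage points)

1. the flask that ends with the higher amount of target, in percent of the starting material charged, or "neither" when 2 percentage points or less lies between them (cedar / elm / neither)
2. final target, as a percentage of the starting material charged, in cedar
3. final target, as a percentage of the starting material charged, in elm

- a reading or a percentage of target counts all its forms, free or not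

- In a one-step world starting material goes straight to target, and the logarithm of the fraction not yet target falls in a straight line. The readings at 50.0 h then give a mean constant of 0.0126 h⁻¹, and with it cedar ends at 21.5% and elm at 53.2%. But that constant gives 9.59% at 8.00 h, where Wednesday's run read 0.5%.
- One more process, a stage that has to fill ahead of target, puts a lag in front of the line. From 30.0 h to 50.0 h the logarithm falls by 0.0222 h⁻¹ in Wednesday's run and 0.0161 h⁻¹ in Saturday's.
- Elm's charge of 0.26 M is twice Wednesday's and half Saturday's, so the mean of the two serves: the late fall rate κ, the hourly fall of the logarithm of the fraction not yet target once the lag is over, 0.0192 h⁻¹.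
- Traced back from the mean of the readings at 30.0 h, this line starts at 17.0 h. Elm moves to 56.1%, and cedar drops to 4.14%.
- The rest is the rounded bend and the dosing. Wednesday's run read 4.8% at 15.0 h, before the line's start, so cedar, stopping at 19.2 h, belongs on the bend, near the 9.6% and 9.5% read at 20.0 h. Cedar's charge also goes in 3.00 h earlier on average than portions do. Elm, dosed like the runs and past the bend, keeps its number.
- The forecast says elm, with 10% for cedar and 57% for elm, on the ground that “formation is nearly linear”. Its straight line in percent and the reckoning here in the logarithm stand 0.90 percentage points apart on elm.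
- The flasks give 10.9% in cedar and 58.0% in elm, so elm ends higher, and the forecast held.

    crystals ⇌ target, rate k1*(cs1 - [target]) while solid is left; crystals form when [target] > cs1 (solubility = 0.140 M, k = 3.60 × 10⁻⁴ s⁻¹)
    second intermediate → decomposed reagent (k = 4.20 × 10⁻⁷ s⁻¹)
    2 open intermediate → homo product (k = 6.20 × 10⁻⁶ M⁻¹ s⁻¹)
    starting material → open intermediate (k = 6.80 × 10⁻⁶ s⁻¹)
    open intermediate + second intermediate → target (k = 5.80 × 10⁻⁵ M⁻¹ s⁻¹)
    partner → second intermediate (k = 9.90 × 10⁻⁶ s⁻¹)

- At 0.800 d in cedar, open intermediate has a half-life of 0.61 d by the coupling with second intermediate, taken as a step by itself, down from 1.1 d at 0.333 d, while starting material has by its own step a half-life twice as long, 1.2 d. Open intermediate is still made 1.19 times faster than it is used, and it stands at 25.8%, with 62.5% of the starting material untouched.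
- Next, the flask cedar left until 50 h: its 10.9% carried forward at κ for 30.8 h gives 50.7%. The computed flask holds 50.4%.

The data are simulated with constants of no real substance; scatter was added.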